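**Retrosynthetic overview**

- Feature: on the benzo ring of the 2H-chromene, O1 (on C8a) and the C8 hydroxyl sit on neighbouring carbons, and each has a five-carbon unit on its other ortho carbon (C4a carries C4=C3–C2Me2, C7 carries prenyl). The benzo ring is therefore a 3,6-diprenylcatechol in which one prenyl group has closed oxidatively onto its neighbouring oxygen.
- Disconnection 1: the aryl ketone C(=O)–aryl bond, giving the Weinreb amide of the chromene propanoate and a 2,4-bis(methoxymethoxy)phenyllithium.
- Disconnection 2 (key): the O1–C2 bond of the pyran ring, opened to a diprenylcatechol ester that is oxidised at an anode to the ortho-quinone, tautomerised and closed by oxa-6π electrocyclisation.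
- Disconnection 3: both prenyl groups, placed by a double aromatic Claisen rearrangement of the bis(1,1-dimethylallyl) ether of methyl dihydrocaffeate (copper-catalysed propargylation, then semihydrogenation).
- Ring order: both benzene rings are bought; the pyran ring is the only ring formed (step 5).

Key step: step 5

Remark: the target has no stereocentre. At the catechol stage the ring carbon bearing the side chain is called C1, the prenyl groups sit on C2 and C5, and the oxygens on C3 and C4; from compound 9 on, chromene numbering (O1 to C8a) is used.

**Route**

Step 1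
Reactants: 1 3-(3,4-dihydroxyphenyl)propanoic acid
Product: 2 methyl 3-(3,4-dihydroxyphenyl)propanoate
Conditions: MeOH, H2SO4 (cat.), reflux
Reagents that add atoms: methanol, CO
Why: Fischer esterification in excess methanol leaves the catechol untouched and masks the acid for the basic and thermal steps that follow.

Step 2
Reactants: 2 methyl 3-(3,4-dihydroxyphenyl)propanoate; 3 3-chloro-3-methylbut-1-yne
Product: 4 methyl 3-[3,4-bis(2-methylbut-3-yn-2-yloxy)phenyl]propanoate
Conditions: 3 (3 equiv), DBU, CuCl2·2H2O (cat.), MeCN, 0 °C, Ar
Reagents that add atoms: none
Why: Copper-catalysed O-propargylation of phenols with a tertiary propargylic chloride proceeds through a copper acetylide-derived electrophile that tolerates crowded phenoxides, so excess chloride should etherify both catechol oxygens, while argon, a catalytic copper load and 0 °C should hold back catechol oxidation and addition of a free phenol to the alkyne.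

Step 3
Reactants: 4 methyl 3-[3,4-bis(2-methylbut-3-yn-2-yloxy)phenyl]propanoate
Product: 5 methyl 3-[3,4-bis(2-methylbut-3-en-2-yloxy)phenyl]propanoate
Conditions: H2 (1 atm), Lindlar catalyst (Pd on CaCO3, poisoned with Pb(OAc)2), quinoline, EtOAc, rt
Reagents that add atoms: none
Why: Lindlar semihydrogenation of the two terminal alkynes, stopped after two equivalents of H2, should give the terminal alkenes without touching the ester or the aryl ethers.

Step 4
Reactants: 5 methyl 3-[3,4-bis(2-methylbut-3-en-2-yloxy)phenyl]propanoate
Product: 6 methyl 3-[3,4-dihydroxy-2,5-bis(3-methylbut-2-en-1-yl)phenyl]propanoate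
Conditions: PhNEt2, 150 °C, Ar
Reagents that add atoms: none
Why: Two aromatic Claisen rearrangements of the 1,1-dimethylallyl ethers, each to the single ortho CH of its oxygen (O4 to C5, O3 to C2) and each followed by tautomerisation, invert the allyl units so that linear prenyl groups arrive at C2 and C5, and the amine solvent buffers the phenols against acid-induced chroman formation.

Step 5
Reactants: 6 methyl 3-[3,4-dihydroxy-2,5-bis(3-methylbut-2-en-1-yl)phenyl]propanoate
Product: 9 methyl 3-[8-hydroxy-2,2-dimethyl-7-(3-methylbut-2-en-1-yl)-2H-chromen-6-yl]propanoate, via ortho-quinone 7 (not isolated), via quinone methide 8 (not isolated)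
Conditions: undivided cell, graphite anode, Pt cathode, Ag/AgCl reference, LiClO4 (0.1 M) in dry MeCN, 2,6-lutidine (2 equiv), anode held at the first oxidation wave of 6, rt, Ar; then 40 °C until 7 is consumed
Reagents that add atoms: none
Why: Proposed new method: at the graphite anode catechol 6 should lose two electrons and two protons (carried by 2,6-lutidine and discharged as H2 at the cathode) to give ortho-quinone 7, whose C5 prenyl CH2 is deprotonated in a vinylogous enolisation through C5=C6–C1=C2–C3=O to the dienyl ortho-quinone methide 8; 8 then closes by a thermal disrotatory oxa-6π electrocyclisation of its O4=C4–C5=CH–CH=CMe2 unit, which forms the O1–C2 bond and the pyran ring and restores the arene with the former O3 as the C8 phenol. The closest known reaction types are the anodic oxidation of catechols to ortho-quinones and the amine- or heat-induced isomerisation of prenyl quinones to 2,2-dimethylchromenols; joining the two under potential control, with two prenyl groups in competition, has not been shown. The pyran ring closes in the 6π-electrocyclic mode and no stereocentre is created. Site selectivity is needed among three vinylogous CH2 groups: the C5 prenyl CH2, flanked by the C6 hydrogen, can align a C–H bond with the quinone π system without strain, its dienolate places charge on the unsubstituted C6, and the exocyclic alkene and pyran derived from it have only a hydrogen as neighbour, whereas the C2 prenyl CH2 is wedged between the C3 carbonyl and the C1 chain and its dienolate places charge on two alkylated carbons, and the side-chain CH2 is benzylic but not allylic and gives a shorter conjugated anion. Reversible enolisation drained by the irreversible, aromatising electrocyclisation should funnel material through the (Z)-isomer of 8 even where the (E)-isomer or another tautomer forms first. A single closure is secured by the potential: monophenol 9 is expected to be oxidised at a distinctly higher potential than catechol 6, so an anode held at the first wave of 6 should stop after one ring, and any quinone reduced at the cathode merely returns to 6.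

Step 6
Reactants: 9 methyl 3-[8-hydroxy-2,2-dimethyl-7-(3-methylbut-2-en-1-yl)-2H-chromen-6-yl]propanoate
Product: 10 methyl 3-[8-(methoxymethoxy)-2,2-dimethyl-7-(3-methylbut-2-en-1-yl)-2H-chromen-6-yl]propanoate
Conditions: MOMCl, i-Pr2NEt, CH2Cl2, 0 °C to rt
Reagents that add atoms: chloromethyl methyl ether, COCCl
Why: O-Alkylation of the C8 phenol with the highly reactive chloromethyl ether should proceed even at this flanked position and removes the acidic proton before the organometallic steps.

Step 7
Reactants: 10 methyl 3-[8-(methoxymethoxy)-2,2-dimethyl-7-(3-methylbut-2-en-1-yl)-2H-chromen-6-yl]propanoate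
Product: 11 N-methoxy-3-[8-(methoxymethoxy)-2,2-dimethyl-7-(3-methylbut-2-en-1-yl)-2H-chromen-6-yl]-N-methylpropanamide
Conditions: MeNH(OMe)·HCl, i-PrMgCl, THF, −20 °C to 0 °C
Reagents that add atoms: N,O-dimethylhydroxylamine hydrochloride, CNOC.Cl
Why: The chloromagnesium amide of N,O-dimethylhydroxylamine, made in the flask with i-PrMgCl, converts methyl esters directly into Weinreb amides at low temperature, conditions under which the MOM ether, the chromene and the prenyl group are inert.

Step 8
Reactants: 12 4-bromobenzene-1,3-diol
Product: 13 1-bromo-2,4-bis(methoxymethoxy)benzene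
Conditions: MOMCl, i-Pr2NEt, CH2Cl2, 0 °C to rt
Reagents that add atoms: chloromethyl methyl ether, COCCl
Why: Double methoxymethylation of the resorcinol gives ethers that survive n-BuLi and stabilise the neighbouring aryllithium by chelation.

Step 9
Reactants: 13 1-bromo-2,4-bis(methoxymethoxy)benzene; 11 N-methoxy-3-[8-(methoxymethoxy)-2,2-dimethyl-7-(3-methylbut-2-en-1-yl)-2H-chromen-6-yl]-N-methylpropanamide
Product: 16 1-[2,4-bis(methoxymethoxy)phenyl]-3-[8-(methoxymethoxy)-2,2-dimethyl-7-(3-methylbut-2-en-1-yl)-2H-chromen-6-yl]propan-1-one, via aryllithium 14 (not isolated), via lithium hemiaminal 15 (not isolated)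
Conditions: 13, n-BuLi, THF, −78 °C; then 11, −78 °C to 0 °C; aq NH4Cl
Reagents that add atoms: none
Why: Bromine–lithium exchange outruns ortho-lithiation at −78 °C, and the resulting aryllithium adds only once to the Weinreb amide because the chelated tetrahedral adduct persists until the aqueous quench, which releases the ketone.

Step 10
Reactants: 16 1-[2,4-bis(methoxymethoxy)phenyl]-3-[8-(methoxymethoxy)-2,2-dimethyl-7-(3-methylbut-2-en-1-yl)-2H-chromen-6-yl]propan-1-one
Product: 17 1-(2,4-dihydroxyphenyl)-3-[8-hydroxy-2,2-dimethyl-7-(3-methylbut-2-en-1-yl)-2H-chromen-6-yl]propan-1-one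
Conditions: HCl in MeOH (1.25 M), 40 °C
Reagents that add atoms: none
Why: Acid-catalysed acetal exchange with methanol removes the three MOM groups as dimethoxymethane, and at 40 °C the 2,2-dimethylchromene and the prenyl group ortho to the C8 phenol are expected to survive.

**Compound list**

1 | 3-(3,4-dihydroxyphenyl)propanoic acid | OC(=O)CCc1ccc(O)c(O)c1 | starting material
2 | methyl 3-(3,4-dihydroxyphenyl)propanoate | COC(=O)CCc1ccc(O)c(O)c1 | intermediate
3 | 3-chloro-3-methylbut-1-yne | C#CC(C)(C)Cl | starting material
4 | methyl 3-[3,4-bis(2-methylbut-3-yn-2-yloxy)phenyl]propanoate | COC(=O)CCc1ccc(OC(C)(C)C#C)c(OC(C)(C)C#C)c1 | intermediate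
5 | methyl 3-[3,4-bis(2-methylbut-3-en-2-yloxy)phenyl]propanoate | COC(=O)CCc1ccc(OC(C)(C)C=C)c(OC(C)(C)C=C)c1 | intermediate
6 | methyl 3-[3,4-dihydroxy-2,5-bis(3-methylbut-2-en-1-yl)phenyl]propanoate | COC(=O)CCc1cc(CC=C(C)C)c(O)c(O)c1CC=C(C)C | intermediate
7 | methyl 3-[2,5-bis(3-methylbut-2-en-1-yl)-3,4-dioxocyclohexa-1,5-dien-1-yl]propanoate (ortho-quinone, not isolated) | COC(=O)CCC1=C(CC=C(C)C)C(=O)C(=O)C(CC=C(C)C)=C1 | intermediate
8 | ortho-quinone methide of 7: C4 carbonyl, C3 enol, (Z)-3-methylbut-2-en-1-ylidene group on C5 with its vinyl group syn to the C4 carbonyl (not isolated) | COC(=O)CCC1=C/C(=C/C=C(C)C)C(=O)C(O)=C1CC=C(C)C | intermediate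
9 | methyl 3-[8-hydroxy-2,2-dimethyl-7-(3-methylbut-2-en-1-yl)-2H-chromen-6-yl]propanoate | COC(=O)CCc1cc2C=CC(C)(C)Oc2c(O)c1CC=C(C)C | intermediate
10 | methyl 3-[8-(methoxymethoxy)-2,2-dimethyl-7-(3-methylbut-2-en-1-yl)-2H-chromen-6-yl]propanoate | COC(=O)CCc1cc2C=CC(C)(C)Oc2c(OCOC)c1CC=C(C)C | intermediate
11 | N-methoxy-3-[8-(methoxymethoxy)-2,2-dimethyl-7-(3-methylbut-2-en-1-yl)-2H-chromen-6-yl]-N-methylpropanamide | CON(C)C(=O)CCc1cc2C=CC(C)(C)Oc2c(OCOC)c1CC=C(C)C | intermediate
12 | 4-bromobenzene-1,3-diol | Oc1ccc(Br)c(O)c1 | starting material
13 | 1-bromo-2,4-bis(methoxymethoxy)benzene | COCOc1ccc(Br)c(OCOC)c1 | intermediate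
14 | [2,4-bis(methoxymethoxy)phenyl]lithium (not isolated) | [Li]c1ccc(OCOC)cc1OCOC | intermediate
15 | lithium 1-[2,4-bis(methoxymethoxy)phenyl]-1-[methoxy(methyl)amino]-3-[8-(methoxymethoxy)-2,2-dimethyl-7-(3-methylbut-2-en-1-yl)-2H-chromen-6-yl]propan-1-olate (racemic tetrahedral adduct, not isolated) | [Li]OC(CCc1cc2C=CC(C)(C)Oc2c(OCOC)c1CC=C(C)C)(N(C)OC)c1ccc(OCOC)cc1OCOC | intermediate
16 | 1-[2,4-bis(methoxymethoxy)phenyl]-3-[8-(methoxymethoxy)-2,2-dimethyl-7-(3-methylbut-2-en-1-yl)-2H-chromen-6-yl]propan-1-one | COCOc1ccc(C(=O)CCc2cc3C=CC(C)(C)Oc3c(OCOC)c2CC=C(C)C)c(OCOC)c1 | intermediate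
17 | 1-(2,4-dihydroxyphenyl)-3-[8-hydroxy-2,2-dimethyl-7-(3-methylbut-2-en-1-yl)-2H-chromen-6-yl]propan-1-one | CC(C)=CCc1c(CCC(=O)c2ccc(O)cc2O)cc2c(c1O)OC(C)(C)C=C2 | target

**Step count**

Total: 10 steps. Longest linear sequence: 9 steps (steps 1 to 7, 9 and 10); step 8 is a one-step side branch.

**Steps most likely to fail**

1. Step 5 (Proposed new method).
   - What may go wrong:
     - Enolisation at the wrong methylene: closure by the wedged C2 prenyl group, or formation of a para-quinone methide from the side-chain CH2 and onward desaturation of the side chain.
     - Slow tautomerisation that leaves the quinone open to conjugate addition at C6.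
     - Passivation of the anode, or oxidation beyond the first wave.
   - Fallback (sets out from 6, returns at 9): the electrolysis is replaced by a stoichiometric sequence of two separate, individually established operations. Catechol 6 is oxidised with Ag2O over MgSO4 in Et2O at 0 °C and the ortho-quinone 7 is isolated by filtration and evaporation. In a second operation 7 is isomerised with catalytic Et3N in toluene at 40 °C, the known base-induced conversion of prenyl quinones into 2,2-dimethylchromenols, to give 9. No compound outside the list is made (F0).

2. Step 4.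
   - What may go wrong:
     - Shift of the O3 allyl group to the oxygen-bearing C4, followed either by a second shift to C6 (para product) or by intramolecular Diels–Alder capture of that dienone by the neighbouring allyl ether.
     - Thermal loss of isoprene from the tertiary ethers.
     - Closure of an ortho-prenylphenol to a chroman.
   - Fallback (sets out from 2, returns at 6): the sigmatropic route is given up for a dissociative O-to-C transfer. Catechol 2 is O-alkylated with 1-bromo-3-methylbut-2-ene and K2CO3 in acetone to methyl 3-[3,4-bis(3-methylbut-2-en-1-yloxy)phenyl]propanoate F1. F1 is stirred with magnesium silicate (Florisil, MgSiO3) in toluene at rt, the known solid-acid-promoted 1,3-shift of aryl prenyl ethers to ortho-prenylphenols, to give 6 without tertiary ethers and without heating.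

3. Step 2.
   - What may go wrong:
     - Stalling at the mono-ether, because the second phenoxide is flanked by a tertiary ether.
     - Oxidation of the catechol by divalent copper.
     - Addition of the remaining phenol to the alkyne of the mono-ether.
   - Fallback (sets out from 2, returns at 5): the alkyne stage is bypassed. Catechol 2 is treated with tert-butyl 2-methylbut-3-en-2-yl carbonate and catalytic Pd(PPh3)4 (zerovalent palladium) in THF at 0 °C. This decarboxylative allylic etherification is known to place 1,1-dimethylallyl groups on phenols and catechol-type diphenols at the more substituted allyl terminus; it gives 5 directly and makes step 3 unnecessary. No compound outside the list is made (F0).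

Further compounds
F0 | step 5 | none | none
F1 | step 4 | methyl 3-[3,4-bis(3-methylbut-2-en-1-yloxy)phenyl]propanoate | COC(=O)CCc1ccc(OCC=C(C)C)c(OCC=C(C)C)c1
F0 | step 2 | none | none
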